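In percent of the solid substrate charged, the next flask repeats ochre at [solid substrate] = 0.24 M, and I must decide when to stop it within 12 h.

| setting | ochre | amber | flask |
|---|---|---|---|
| solid substrate | 0.24 M | 0.48 M | 0.24 M |
| gas phase | 110 mM (held) | 110 mM (held) | 110 mM (held) |
| protic impurity | 0.12 M | 0.12 M | 0.120 M |
| remark | the very flask that is asked about, followed so far | run made earlier |  |
| time |  |  | 12 h |

ochre run (percent of the solid substrate charged)

| time / min | target / % | solid substrate / % |
|---|---|---|
| 20.0 | 17.9 | 0.3 |
| 40.0 | 18.9 | 0.5 |
| 60.0 | 17.7 | 0 |
| 80.0 | 16.4 | 0 |

amber run (percent of the solid substrate charged)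

| time / h | target / % | solid substrate / % |
|---|---|---|
| 1.50 | 16.9 | 0 |
| 4.00 | 16.0 | 0 |
| 8.00 | 15.6 | 0.6 |
| 12.0 | 15.9 | 0.2 |

(readings scatter by 0.3 percentage points)

- solid, in amounts per volume of the solution: solid substrate
- at the start none of the gas is dissolved
- steps that have been proposed: gas phase <-> dissolved gas; starting material + dissolved gas -> target; starting material -> side product; target <-> isomer of the product; dissolved gas + protic impurity -> quenched reagent; solid substrate <-> starting material
- at the start none of the solid substrate is in solution

1. the moment within 12 h at which there is most target
2. the amount of target, in percent of the solid substrate charged, at that time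
3. the first time at which target reaches 13 %, in the same percent

Ochre's highest reading is 18.9 % at 40.0 min, and it then falls to 16.4 % at 80.0 min. Amber, with twice the charge, reads about 15.8 % over its last 2 readings, and I take that as the late level of the ochre recipe too. I call the late level divided by the peak reading the keep: 0.833. The zero of this scale is a keep of 1, where peak and late level are equal and the stopping time costs nothing.

For the next flask I reckon that waiting until 12 h costs 3.1 percentage points against a scatter of 0.3 points. So I plan to stop it near 40.0 min, at about 18.9 %, with the charge as in ochre, choosing kinetic against thermodynamic control. Ochre already reads 17.9 % at 20.0 min, so I expect 13 % on the rise before that reading. My late level stays above 13 %.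

The forecast gives 0.58 h, 19 % and 0.2 h, with “an equilibrium level near 12–13 %, lower than amber's”, which differs from my late level.

The flask gives most target, 19.0 %, at 0.515 h, and reaches 13 % at 0.191 h.

    gas phase ⇌ dissolved gas, rate k1*(csat - [dissolved gas]) (kL = 0.0380 s⁻¹)
    starting material + dissolved gas → target (k = 0.00370 M⁻¹ s⁻¹)
    starting material → side product (k = 4.60 × 10⁻⁴ s⁻¹)
    target ⇌ isomer of the product (K = 1.90, k = 9.10 × 10⁻⁴ s⁻¹)
    dissolved gas + protic impurity → quenched reagent (k = 0.00230 M⁻¹ s⁻¹)
    solid substrate ⇌ starting material, rate k6*(cs6 - [starting material]) while solid is left; crystals form when [starting material] > cs6 (solubility = 0.170 M, k = 0.0160 s⁻¹)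

Target and isomer of the product relax, both ways together, with a half-life of 0.139 h, shorter than 12 h, and at 12.0 h the flask holds 16.0 % target beside 30.4 % isomer of the product. The flask's own keep is 0.842, and the neighbouring flask, read at 50 h, shows 16.0 % after a highest 19.0 %, a keep of 0.842.

All runs are simulated on assumed constants; scatter was added.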